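Three neighbouring runs differ in one thing, the reagent charge.

    target → over-reaction product (k1 = 0.0044 min⁻¹)
    second substrate + reagent → second product (k2 = 0.018 L mol⁻¹ min⁻¹)
    third substrate + reagent → third product (k3 = 0.0033 L mol⁻¹ min⁻¹)
    starting material + reagent → target (k4 = 0.017 L mol⁻¹ min⁻¹)

| flask | starting material | reagent | second substrate | third substrate | time |
|---|---|---|---|---|---|
| zeta | 0.050 M | 0.100 M | 0.0500 M | 0.0500 M (fed, over 20 h) | 20 h |
| alpha | 0.050 M | 0.300 M | 0.0500 M | 0.0500 M (fed, over 20 h) | 20 h |
| delta | 0.050 M | 1.00 M | 0.0500 M | 0.0500 M (fed, over 20 h) | 20 h |

- "hardly changes" means that all values lie within two and a half points (for a concentration: within two and a half percent of the largest)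
- run time (zeta): 20 h

* amount of target at the end, in percent of the starting material charged for zeta, alpha, delta, in this order
* how the row runs (falls all the way / hardly changes / rises all the way / rises, then falls / falls, then rises)

Two colleagues dispute the row, and both start from one number. For delta, 3.86 is the making ratio: the constant of making times the reagent concentration, divided by the constant of target loss. At their charges, zeta has 0.386 and alpha 1.16.

The first colleague looks at the peak. With reagent held at its charge (pseudo-first-order), target peaks at 62.4% of the starting material in delta, against 21.2% in zeta. So she expects the row to rise.

The second colleague looks at the clock. The half-life of target is 2.6 h, short against the 20 h run. Delta's peak comes at about 1.79 h, long before the end. The forecast is his: 5.5%, 3.1% and 0.7%, so the row falls all the way. In his words, “more reagent simply uses up the starting material earlier and leaves the target longer to decay”.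

My own reckoning solves both ends and joins them. With a steady ratio m, the target share is m over m less one, times the difference of two decays, the starting material's and the target's. In delta the ratio is high, and the starting-material decay has died away by the end. That leaves 0.687%.

Zeta is the slow end. Its reagent charge equals the two substrates together, and their constants are close. The third substrate has the longer half-life, 35 h against 6.8 h, so I set it aside. Reagent then stays at twice the starting material. The fraction left in zeta is one over one plus twice the constant, the charge and the time: 32.9%. The ratio has sunk to 0.127. The feed goes as the square of that fraction, so target rides on it at the ratio times the fraction, over one less twice the ratio: 5.61%.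

Alpha lies at the join. The steady formula gives 2.11% at the reagent charge. With the 0.200 M left after both substrates, the ratio is 0.773 and the share 4.02%. So I commit to a bracket for alpha where the forecast gives a point, and to a falling row.

The simulation gives 5.60%, 3.10% and 0.703%, and the row falls all the way. At 10.0 h part of the first colleague's rise still stands: target is 13.1% in zeta and 18.0% in alpha. Delta is already below both: the making ratio of 3.86 puts it at 9.63% at that same time, and delta holds 9.84%.

The numbers are made up; the result is computed.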